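The route rests on cutting C15–C16 in ring D. In the bicyclo[3.2.1]octanone made up of rings C and D, the C15 carbonyl is bonded to the quaternary carbon C8 and C16 to the methine C13, so C15–C8–C14–C13=C16 is a pent-4-enal. One operation adds the formyl C–H bond across the C13=C16 methylene. It makes C15–C16 and C13–H, closes ring D and derives C13 from C8. Precursor 24 joins ring A to a ring C cyclohexene through C9–C10 and carries CHO and a chelating CH2OBn on C8. It comes from enolate arylation and an auxiliary-controlled Birch reductive alkylation. Seven routine steps then add C17, the acetates, the epoxide and the lactol.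

Key step: step 18

Numbering: ring A = C1, C2 (both OAc), C3, C4 (Me2), C5, C10 (methyl C20); ring B = C5, C6 (lactol), O, C7, C8, C9, C10; ring C = C8, C9, C11, C12, C13, C14; ring D = C8, C15 (C=O), C16 (bears methyl C17), C13, C14.
Remark on the key step: an acyl metal hydride chelated to C13=C16 reaches only the alkene face cis to the formyl group and adds syn, which leaves C16 trans to C15 and unable to bridge. The net hydroacylation is therefore run stepwise with a Lewis acid, C–C bond first and hydrogen to the outer face of C13 afterwards.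
Assumption 1: the pyrrolidine auxiliary is taken to direct BnOCH2Cl to one C8 face, as expected for 2-alkylbenzamides of this amine, and the enantiomer that gives C8 as drawn is chosen by trial.
Assumption 2: C6 is an anomeric centre and is taken to equilibrate to the (6R) lactol drawn.

Step 1
Reactants: 1 2,4,4-trimethylcyclohex-2-en-1-one
Product: 2 (1S)-2,4,4-trimethylcyclohex-2-en-1-ol
Conditions: (R)-2-methyl-CBS-oxazaborolidine (10 mol%), BH3·SMe2, THF, −20 °C; aqueous work-up
Reagents that add atoms: none
Why: Corey–Bakshi–Shibata reduction, in which the oxazaborolidine binds the ketone with the α-methylalkenyl arm as the large group, so hydride reaches one face only and sets the sacrificial (S)-carbinol at C1.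

Step 2
Reactants: 2 (1S)-2,4,4-trimethylcyclohex-2-en-1-ol
Product: 3 stannylmethyl ether of 2
Conditions: KH, THF, 0 °C; Bu3SnCH2I, rt
Reagents that add atoms: tributyl(iodomethyl)stannane CCCC[Sn](CI)(CCCC)CCCC
Why: Williamson etherification of the potassium alkoxide with a primary iodide, which leaves the carbinol centre untouched.

Step 3
Reactants: 3 stannylmethyl ether of 2
Product: 5 (R)-α-cyclogeraniol, via lithiomethyl ether 4 (not isolated)
Conditions: n-BuLi, THF, −78 °C
Reagents that add atoms: n-butyllithium [Li]CCCC
Why: Tin–lithium exchange followed by a Wittig–Still [2,3]-sigmatropic rearrangement passes the CH2O unit (C6) suprafacially from O-1 to C5, so the C1 configuration is transferred to C5 while the alkene moves to C1=C10.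

Step 4
Reactants: 5 (R)-α-cyclogeraniol
Product: 6 TIPS ether of 5
Conditions: TIPSCl, imidazole, DMF, rt
Reagents that add atoms: chlorotriisopropylsilane CC(C)[Si](Cl)(C(C)C)C(C)C
Why: Silylation of the primary alcohol gives an ether that tolerates dissolving metal, hydride, Lewis acid and mild aqueous acid.

Step 5
Reactants: 6 TIPS ether of 5
Product: 8 ring A alcohol, via alkylborane 7 (not isolated)
Conditions: BH3·THF, THF, 0 °C to rt; NaOH, H2O2
Reagents that add atoms: borane B; hydrogen peroxide OO
Why: Hydroboration–oxidation places boron on the less substituted C1 by syn addition anti to the C5 side chain, and both new centres are erased or reset later.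

Step 6
Reactants: 8 ring A alcohol
Product: 9 ring A ketone
Conditions: (n-Pr4N)RuO4 (5 mol%), NMO, 4 Å molecular sieves, CH2Cl2, rt
Reagents that add atoms: none
Why: Ley–Griffith oxidation of the secondary alcohol gives the C1 ketone without touching C5.

Step 7
Reactants: 9 ring A ketone
Product: 10 C2-blocked enaminone
Conditions: t-BuOCH(NMe2)2, toluene, 100 °C
Reagents that add atoms: tert-butoxybis(dimethylamino)methane CC(C)(C)OC(N(C)C)N(C)C
Why: Aminomethylenation can occur only at the α-methylene C2, so the vinylogous amide blocks C2, leaves C10–H as the one acidic site and already marks C2 for oxidation.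

Step 8
Reactants: 11 2-bromo-5-methoxybenzoic acid; 12 2-(methoxymethyl)pyrrolidine (enantiomer as required for C8 of 20)
Product: 14 bromo amide, via acid chloride 13 (not isolated)
Conditions: (COCl)2, DMF (cat.), CH2Cl2, 0 °C to rt; then 12, Et3N, CH2Cl2, 0 °C
Reagents that add atoms: oxalyl chloride ClC(=O)C(=O)Cl
Why: Acylation of the secondary amine through the acid chloride attaches the auxiliary without affecting its stereocentre.

Step 9
Reactants: 10 C2-blocked enaminone; 14 bromo amide
Product: 15 C10-arylated ketone
Conditions: Pd(OAc)2 (10 mol%), P(t-Bu)3 (20 mol%), NaOt-Bu, toluene, 80 °C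
Reagents that add atoms: none
Why: Palladium-catalysed α-arylation of an α'-blocked ketone enolate forms C9–C10, and the aryl group enters anti to the C5 CH2OTIPS group and away from the axial C4 methyl, which sets quaternary C10.

Step 10
Reactants: 15 C10-arylated ketone
Product: 16 diosphenol
Conditions: O2, tetraphenylporphyrin (cat.), visible light, CH2Cl2, −20 °C
Reagents that add atoms: oxygen O=O
Why: Singlet-oxygen cleavage of the enaminone C=C through a dioxetane turns C2 into a carbonyl group, and the 1,2-dione rests as its enol towards C3.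

Step 11
Reactants: 16 diosphenol
Product: 17 cis-1,2-diol
Conditions: NaBH4, MeOH–THF, 0 °C to rt
Reagents that add atoms: none
Why: Borohydride reduction of the dione tautomer: at C2 the syn-axial C20 and C4 methyl groups close the upper face so hydride enters from below (axial 2-OH), and at C1 axial attack anti to C20 gives the equatorial 1-OH, hence the cis-diol on the C20 face.

Step 12
Reactants: 17 cis-1,2-diol
Product: 18 acetonide aryl amide
Conditions: Me2C(OMe)2, PPTS (cat.), CH2Cl2, rt
Reagents that add atoms: 2,2-dimethoxypropane COC(C)(C)OC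
Why: Transketalisation closes the dioxolane only on a cis-diol and masks both hydroxyl groups for the strongly basic steps ahead.

Step 13
Reactants: 18 acetonide aryl amide
Product: 20 Birch diene, via potassium enolate 19 (not isolated)
Conditions: K (2.5 equiv), t-BuOH (1 equiv), NH3–THF, −78 °C; piperylene; BnOCH2Cl, −78 °C
Reagents that add atoms: potassium [K]; benzyl chloromethyl ether ClCOCc1ccccc1
Why: Birch reductive alkylation, in which reduction at C8 and C12 leaves OMe and C10 on the surviving double bonds, and the methoxymethyl arm chelated in enolate 19 covers one face so that the electrophile (C7) enters from the other and sets quaternary C8.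

Step 14
Reactants: 20 Birch diene
Product: 21 C13 ketone
Conditions: oxalic acid (cat.), THF–H2O, 0 °C to rt
Reagents that add atoms: water O
Why: Mild enol ether hydrolysis unmasks the C13 ketone while C9=C11 stays out of conjugation and the acetonide and silyl ether survive.

Step 15
Reactants: 21 C13 ketone
Product: 22 methylene amide
Conditions: Cp2TiMe2, toluene, 70 °C, dark
Reagents that add atoms: dimethyltitanocene [CH3-].[CH3-].[Ti+4].c1cc[cH-]c1.c1cc[cH-]c1
Why: Petasis methylenation is non-basic, so the doubly activated C12 hydrogens are not removed, and the hindered amide reacts far more slowly than the ketone.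

Step 16
Reactants: 22 methylene amide
Product: 23 methylene alcohol
Conditions: LiNH2BH3 (from BH3·NH3 and n-BuLi), THF, 0 °C to rt; aqueous work-up
Reagents that add atoms: none
Why: Reduction of a tertiary amide with lithium amidotrihydroborate proceeds with C–N cleavage even next to a quaternary carbon, releasing the auxiliary and giving the C15 primary alcohol.

Step 17
Reactants: 23 methylene alcohol
Product: 24 methylene aldehyde
Conditions: (n-Pr4N)RuO4 (5 mol%), NMO, 4 Å molecular sieves, CH2Cl2, rt
Reagents that add atoms: none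
Why: Ley–Griffith oxidation stops at the non-enolisable aldehyde and leaves both alkenes untouched.

Step 18
Reactants: 24 methylene aldehyde
Product: 25 bicyclic 15-ketone
Conditions: MeAlCl2 (3 equiv), CH2Cl2, −78 °C to 0 °C; aqueous work-up
Reagents that add atoms: none
Why: Proposed new method: excess MeAlCl2 turns the β-benzyloxy aldehyde into a cationic six-membered aluminium chelate (O=C15–C8–C7–OBn), the C16 terminus of the 1,1-disubstituted alkene attacks C15 in the ring C conformer that holds C15 pseudoaxial, charge builds at tertiary C13, the exo hydrogen of C16 shifts to C13 and the former formyl hydrogen shifts from C15 to C16, which unmasks the C15 ketone, so the net change is addition of the C15–H bond across C13=C16. The closest known reaction type is the alkylaluminium halide induced cyclisation of γ,δ-unsaturated aldehydes and ketones to cyclopentanones by a Prins-type closure and two consecutive 1,2-shifts, which has not been shown where the cation sits at a bridgehead. Ring D closes in the 5-endo-trig mode at the alkene (exo at the carbonyl group) and spans C8 and C13 of ring C as a 1,3-diaxial two-carbon bridge. C13 is controlled by C8, because the bridge can only form cis and the migrating hydrogen can only enter the outward lobe at C13, anti to the new C15–C16 bond. The step needs selectivity for C13=C16 over C9=C11 and for hydride shift over proton loss: C9=C11 could only give a four-membered ring, every alkene from proton loss or an ene pathway would violate Bredt's rule, quaternary C8 prevents enolisation, MeAlCl2 destroys adventitious acid, and chelation keeps the Lewis acid away from the hindered acetonide and silyl ether. This stepwise anti addition is chosen because any concerted syn addition of an acyl metal hydride would place C16 trans to C15.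

Step 19
Reactants: 25 bicyclic 15-ketone
Product: 27 C16-methylene ketone, via Mannich base 26 (not isolated)
Conditions: CH2(NMe2)2, Ac2O, DMF, 95 °C
Reagents that add atoms: bis(dimethylamino)methane CN(C)CN(C)C
Why: Mannich methylenation with the iminium acetate made in situ can occur only at C16, since C8 is quaternary, and thermal loss of dimethylamine gives the exocyclic enone carrying C17.

Step 20
Reactants: 27 C16-methylene ketone
Product: 28 enone diol
Conditions: AcOH–THF–H2O (3:1:1), 50 °C
Reagents that add atoms: none
Why: Acid hydrolysis opens the strained cis-fused dioxolane while the hindered TIPS ether, the benzyl ether and both alkenes persist.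

Step 21
Reactants: 28 enone diol
Product: 29 enone diacetate
Conditions: Ac2O, DMAP, pyridine, 40 °C
Reagents that add atoms: acetic anhydride CC(=O)OC(C)=O
Why: DMAP-catalysed acetylation esterifies both hindered secondary alcohols with retention at C1 and C2.

Step 22
Reactants: 29 enone diacetate
Product: 30 epoxide
Conditions: dimethyldioxirane, acetone–CH2Cl2, 0 °C
Reagents that add atoms: dimethyldioxirane CC1(C)OO1
Why: Dioxirane epoxidation takes the electron-rich trisubstituted C9=C11 in preference to the electron-poor enone and approaches from the exo face, syn to C14 and anti to the C15–C16 bridge, which sets C9 and C11.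

Step 23
Reactants: 30 epoxide
Product: 31 C6 alcohol
Conditions: Bu4NF, AcOH (1:1), THF, rt to 40 °C
Reagents that add atoms: none
Why: Buffered fluoride desilylation frees the C6 alcohol under near-neutral conditions that spare the epoxide, the acetates and the enone.

Step 24
Reactants: 31 C6 alcohol
Product: 32 C6 aldehyde
Conditions: (n-Pr4N)RuO4 (5 mol%), NMO, 4 Å molecular sieves, CH2Cl2, rt
Reagents that add atoms: none
Why: Ley–Griffith oxidation gives the aldehyde under non-acidic conditions, and the equatorial C5 substituent has no drive to epimerise.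

Step 25
Reactants: 32 C6 aldehyde
Product: 34 CNP0210140.1 (target), via hydroxy aldehyde 33 (not isolated)
Conditions: H2 (1 atm), Pd/C (10%), EtOAc, rt
Reagents that add atoms: none
Why: Heterogeneous hydrogenation adds H2 to C16=C17 from the exo face (C14 side) so that C17 ends endo (16R) with no later step to scramble it, and benzyl ether hydrogenolysis frees the C7 hydroxyl, which adds to the C6 aldehyde and closes ring B as the lactol.

Compound list
1 | 2,4,4-trimethylcyclohex-2-en-1-one | CC1=CC(C)(C)CCC1=O | starting material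
2 | (1S)-2,4,4-trimethylcyclohex-2-en-1-ol | CC1=CC(C)(C)CC[C@@H]1O | intermediate
3 | tributyl{[(1S)-2,4,4-trimethylcyclohex-2-en-1-yl]oxymethyl}stannane | CC1=CC(C)(C)CC[C@@H]1OC[Sn](CCCC)(CCCC)CCCC | intermediate
4 | lithiomethyl ether of 2 (not isolated) | CC1=CC(C)(C)CC[C@@H]1OC[Li] | intermediate
5 | (R)-α-cyclogeraniol, [(1R)-2,6,6-trimethylcyclohex-2-en-1-yl]methanol | CC1=CCCC(C)(C)[C@H]1CO | intermediate
6 | triisopropylsilyl ether of 5 | CC1=CCCC(C)(C)[C@H]1CO[Si](C(C)C)(C(C)C)C(C)C | intermediate
7 | C1 alkylborane, boron and H-10 anti to the C5 side chain (not isolated) | C[C@@H]1[C@H](CO[Si](C(C)C)(C(C)C)C(C)C)C(C)(C)CC[C@H]1B | intermediate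
8 | (1R,2R,3S)-2,4,4-trimethyl-3-(triisopropylsilyloxymethyl)cyclohexan-1-ol | C[C@@H]1[C@H](CO[Si](C(C)C)(C(C)C)C(C)C)C(C)(C)CC[C@H]1O | intermediate
9 | (2R,3S)-2,4,4-trimethyl-3-(triisopropylsilyloxymethyl)cyclohexan-1-one | C[C@@H]1[C@H](CO[Si](C(C)C)(C(C)C)C(C)C)C(C)(C)CCC1=O | intermediate
10 | (2R,3S,6E)-6-(dimethylaminomethylidene) derivative of 9 | C[C@@H]1[C@H](CO[Si](C(C)C)(C(C)C)C(C)C)C(C)(C)C/C(=C\N(C)C)C1=O | intermediate
11 | 2-bromo-5-methoxybenzoic acid | COc1ccc(Br)c(C(=O)O)c1 | starting material
12 | 2-(methoxymethyl)pyrrolidine (one enantiomer; the SMILES omit its stereocentre here and in every compound that carries it) | COCC1CCCN1 | starting material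
13 | 2-bromo-5-methoxybenzoyl chloride (not isolated) | COc1ccc(Br)c(C(=O)Cl)c1 | intermediate
14 | N-(2-bromo-5-methoxybenzoyl)-2-(methoxymethyl)pyrrolidine | COCC1CCCN1C(=O)c1cc(OC)ccc1Br | intermediate
15 | C10-arylated enaminone ketone, aryl on quaternary C10 trans to the C5 CH2OTIPS group (5R,10R) | O=C1/C(=C/N(C)C)CC(C)(C)[C@@H](CO[Si](C(C)C)(C(C)C)C(C)C)[C@]1(C)c1ccc(OC)cc1C(=O)N1CCCC1COC | intermediate
16 | diosphenol, the 2-hydroxy-2-en-1-one tautomer of the C1,C2-dione | O=C1C(O)=CC(C)(C)[C@@H](CO[Si](C(C)C)(C(C)C)C(C)C)[C@]1(C)c1ccc(OC)cc1C(=O)N1CCCC1COC | intermediate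
17 | cis-1,2-diol, both OH on the C20 face (1-OH equatorial, 2-OH axial) | O[C@H]1CC(C)(C)[C@@H](CO[Si](C(C)C)(C(C)C)C(C)C)[C@](C)(c2ccc(OC)cc2C(=O)N2CCCC2COC)[C@H]1O | intermediate
18 | C1,C2-acetonide of 17 | CC1(C)O[C@H]2CC(C)(C)[C@@H](CO[Si](C(C)C)(C(C)C)C(C)C)[C@](C)(c3ccc(OC)cc3C(=O)N3CCCC3COC)[C@H]2O1 | intermediate
19 | potassium amide enolate, C8=C15 exocyclic, C9=C11 and C13=C14 in ring C (not isolated) | [K+].CC1(C)O[C@H]2CC(C)(C)[C@@H](CO[Si](C(C)C)(C(C)C)C(C)C)[C@](C)(C3=CCC(OC)=CC3=C([O-])N4CCCC4COC)[C@H]2O1 | intermediate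
20 | 1,4-diene methyl enol ether with quaternary C8 (CH2OBn and amide), C8 as in the target | CC1(C)O[C@H]2CC(C)(C)[C@@H](CO[Si](C(C)C)(C(C)C)C(C)C)[C@](C)(C3=CCC(OC)=C[C@@]3(COCc4ccccc4)C(=O)N5CCCC5COC)[C@H]2O1 | intermediate
21 | β,γ-unsaturated C13 ketone | CC1(C)O[C@H]2CC(C)(C)[C@@H](CO[Si](C(C)C)(C(C)C)C(C)C)[C@](C)(C3=CCC(=O)C[C@@]3(COCc4ccccc4)C(=O)N5CCCC5COC)[C@H]2O1 | intermediate
22 | C13-methylene amide | CC1(C)O[C@H]2CC(C)(C)[C@@H](CO[Si](C(C)C)(C(C)C)C(C)C)[C@](C)(C3=CCC(=C)C[C@@]3(COCc4ccccc4)C(=O)N5CCCC5COC)[C@H]2O1 | intermediate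
23 | C13-methylene C15 alcohol | CC1(C)O[C@H]2CC(C)(C)[C@@H](CO[Si](C(C)C)(C(C)C)C(C)C)[C@](C)(C3=CCC(=C)C[C@@]3(COCc4ccccc4)CO)[C@H]2O1 | intermediate
24 | methylene aldehyde, precursor of the key step | CC1(C)O[C@H]2CC(C)(C)[C@@H](CO[Si](C(C)C)(C(C)C)C(C)C)[C@](C)(C3=CCC(=C)C[C@@]3(COCc4ccccc4)C=O)[C@H]2O1 | intermediate
25 | bicyclic 15-ketone, product of the key step, C13 as in the target | CC1(C)O[C@H]2CC(C)(C)[C@@H](CO[Si](C(C)C)(C(C)C)C(C)C)[C@](C)(C3=CC[C@@H]4C[C@@]3(COCc5ccccc5)C(=O)C4)[C@H]2O1 | intermediate
26 | C16 dimethylaminomethyl ketone, C16 not defined (not isolated) | CC1(C)O[C@H]2CC(C)(C)[C@@H](CO[Si](C(C)C)(C(C)C)C(C)C)[C@](C)(C3=CC[C@@H]4C[C@@]3(COCc5ccccc5)C(=O)C4CN(C)C)[C@H]2O1 | intermediate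
27 | C16-methylene 15-ketone | CC1(C)O[C@H]2CC(C)(C)[C@@H](CO[Si](C(C)C)(C(C)C)C(C)C)[C@](C)(C3=CC[C@@H]4C[C@@]3(COCc5ccccc5)C(=O)C4=C)[C@H]2O1 | intermediate
28 | enone 1,2-diol | O[C@H]1CC(C)(C)[C@@H](CO[Si](C(C)C)(C(C)C)C(C)C)[C@](C)(C2=CC[C@@H]3C[C@@]2(COCc4ccccc4)C(=O)C3=C)[C@H]1O | intermediate
29 | enone 1,2-diacetate | CC(=O)O[C@H]1CC(C)(C)[C@@H](CO[Si](C(C)C)(C(C)C)C(C)C)[C@](C)(C2=CC[C@@H]3C[C@@]2(COCc4ccccc4)C(=O)C3=C)[C@H]1OC(C)=O | intermediate
30 | 9,11-epoxide, oxygen anti to the C15–C16 bridge | CC(=O)O[C@H]1CC(C)(C)[C@@H](CO[Si](C(C)C)(C(C)C)C(C)C)[C@](C)([C@@]23O[C@@H]2C[C@@H]4C[C@@]3(COCc5ccccc5)C(=O)C4=C)[C@H]1OC(C)=O | intermediate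
31 | epoxy C6 alcohol | CC(=O)O[C@H]1CC(C)(C)[C@@H](CO)[C@](C)([C@@]23O[C@@H]2C[C@@H]4C[C@@]3(COCc5ccccc5)C(=O)C4=C)[C@H]1OC(C)=O | intermediate
32 | epoxy C6 aldehyde | CC(=O)O[C@H]1CC(C)(C)[C@@H](C=O)[C@](C)([C@@]23O[C@@H]2C[C@@H]4C[C@@]3(COCc5ccccc5)C(=O)C4=C)[C@H]1OC(C)=O | intermediate
33 | (16R)-C7 hydroxy C6 aldehyde (not isolated) | CC(=O)O[C@H]1CC(C)(C)[C@@H](C=O)[C@](C)([C@@]23O[C@@H]2C[C@@H]4C[C@@]3(CO)C(=O)[C@@H]4C)[C@H]1OC(C)=O | intermediate
34 | CNP0210140.1 (1R,2S,5R,6R,8S,9S,10S,11R,13S,16R in the numbering above) | CC(=O)O[C@H]1CC(C)(C)[C@H]2[C@H](O)OC[C@@]34C[C@@H](C[C@H]5O[C@]53[C@]2(C)[C@H]1OC(C)=O)[C@@H](C)C4=O | target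

Total step count: 25. Longest linear sequence: 24 (steps 1–7 and 9–25).

Steps most likely to fail

1. Step 18 (Proposed new method). The closure may stall because positive charge has to build at a bridgehead carbon. The charge may also drain through a competing hydride shift from C12 towards the neighbouring alkene, or the Lewis acid may strip the acetonide. The fallback uses known chemistry and makes C15–C16 by carbanion acylation. It sets out from 22 and comes back at 25. Hydroboration–oxidation with 9-BBN, then NaOH and H2O2, touches only the C13=C16 methylene and gives the C16 hydroxy amide F1. I2, PPh3 and imidazole convert this into the C16 iodo amide F2. t-BuLi in Et2O–pentane at −78 °C then brings about iodine–lithium exchange, and the primary alkyllithium acylates itself on the tertiary amide (Parham-type cyclisation) to release 25 on work-up. Only the C13 isomer with C16 cis to C15 can close, so the other isomer from the hydroboration is removed at this point.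

2. Step 9. Reductive elimination at the crowded tetrasubstituted enolate carbon may be too slow next to the bulky, chelating ortho amide, so that loss of bromine from the aryl partner overtakes coupling. The fallback attaches the auxiliary after the hindered C–C bond has been made. It sets out from 11 and 10 and comes back at 15. MeOH with catalytic H2SO4 gives the methyl bromo ester F3. The same palladium arylation of 10, with K3PO4 as base, then meets a smaller ortho group that does not chelate and gives the keto ester F4. LiI in refluxing pyridine cleaves the methyl ester by attack at the methyl group to give the keto acid F5. (COCl)2 gives the acid chloride F6, which acylates 12 in the presence of Et3N to give 15.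

3. Step 13. Facial selectivity may be poor if the auxiliary and the chiral ring A substituent oppose each other, or the crowded enolate may be protonated before it is alkylated. The fallback separates reduction from alkylation. It sets out from 18 and comes back at 19 and 20. The same K–NH3 reduction, quenched with NH4Cl, gives the 1,4-dihydro amide F7. KN(SiMe3)2 in THF at −78 °C regenerates enolate 19 free of ammonia and tert-butoxide, so that counter-ion, additive and temperature can be chosen independently. BnOCH2Cl then gives 20.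

Further compounds
F1 | step 18 | C16 hydroxy amide, C16 cis to C15 | CC1(C)O[C@H]2CC(C)(C)[C@@H](CO[Si](C(C)C)(C(C)C)C(C)C)[C@](C)(C3=CC[C@@H](CO)C[C@@]3(COCc4ccccc4)C(=O)N5CCCC5COC)[C@H]2O1
F2 | step 18 | C16 iodo amide | CC1(C)O[C@H]2CC(C)(C)[C@@H](CO[Si](C(C)C)(C(C)C)C(C)C)[C@](C)(C3=CC[C@@H](CI)C[C@@]3(COCc4ccccc4)C(=O)N5CCCC5COC)[C@H]2O1
F3 | step 9 | methyl 2-bromo-5-methoxybenzoate | COC(=O)c1cc(OC)ccc1Br
F4 | step 9 | C10-arylated keto ester | O=C1/C(=C/N(C)C)CC(C)(C)[C@@H](CO[Si](C(C)C)(C(C)C)C(C)C)[C@]1(C)c1ccc(OC)cc1C(=O)OC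
F5 | step 9 | C10-arylated keto acid | O=C1/C(=C/N(C)C)CC(C)(C)[C@@H](CO[Si](C(C)C)(C(C)C)C(C)C)[C@]1(C)c1ccc(OC)cc1C(=O)O
F6 | step 9 | C10-arylated keto acid chloride | O=C1/C(=C/N(C)C)CC(C)(C)[C@@H](CO[Si](C(C)C)(C(C)C)C(C)C)[C@]1(C)c1ccc(OC)cc1C(=O)Cl
F7 | step 13 | 1,4-dihydro amide, C8 not defined | CC1(C)O[C@H]2CC(C)(C)[C@@H](CO[Si](C(C)C)(C(C)C)C(C)C)[C@](C)(C3=CCC(OC)=CC3C(=O)N4CCCC4COC)[C@H]2O1
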